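Numbering: coumarin O1–C8a; side chain C1' (ketone), C2' (stereocentre), C3' (isopropyl CH).
Retrosynthesis: cut the C2'–O senecioate, then the O1–C2 lactone bond together with the C3=C4 double bond, then the benzene ring at C8a–C8, C7–C6 and C8a–C4a, with C5–C6 traced to a Wolff shift; this leaves diazo enone 4 and methoxyalkyne 12.
Enabling feature: the benzene ring of the coumarin carries four adjacent substituents (C4a carbon, C8a oxygen, C8 side chain, C7 methoxy), a 2-substituted resorcinol monomethyl ether, which is the pattern a vinylketene and an alkoxyalkyne give, with every neighbour placed by connectivity.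
Forward order: two open chains (steps 1–2 and 3–7); benzene ring first (step 8); pyranone ring second (closure in step 10, C3=C4 in step 11); then the C1' ketone (steps 12–13) and the C2' ester (steps 14–15).
Stereochemistry: C2' (R) comes from (R)-2-hydroxy-3-methylbutanoic acid 5 and no bond to it is ever broken; it sits next to a carbonyl only from step 13 on, under non-basic conditions. C1' is a temporary carbinol centre that step 13 erases.

Key step: step 8

Assumption: the configuration of the temporary C1' carbinol centre is immaterial; it is drawn throughout as the Felkin–Anh (anti) epimer, and any minor epimer would be carried along because step 13 converts both into the same ketone.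

Step 1
Reactants: 1 methyl 4-oxobutanoate
Product: 2 methyl (E)-6-oxohept-4-enoate
Conditions: Ph3P=CHC(O)CH3, CH2Cl2, 40 °C
Reagents that add atoms: 1-(triphenylphosphoranylidene)propan-2-one, CC(=O)C=P(c1ccccc1)(c1ccccc1)c1ccccc1
Why: Wittig olefination with an acyl-stabilised ylide, which attacks the aldehyde but not the ester and should deliver the E-enone because oxaphosphetane formation from stabilised ylides is reversible and controlled by product stability.

Step 2
Reactants: 2 methyl (E)-6-oxohept-4-enoate
Product: 4 methyl (E)-7-diazo-6-oxohept-4-enoate, via trifluoroacetyl diketone 3 (not isolated)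
Conditions: LiN(SiMe3)2, THF, −78 °C; CF3CO2CH2CF3; aq. HCl work-up; then MsN3, Et3N, H2O, MeCN, 20 °C
Reagents that add atoms: methanesulfonyl azide, CS(=O)(=O)N=[N+]=[N-]
Why: Detrifluoroacetylative (Regitz-type) diazo transfer: LiN(SiMe3)2 removes a ketone methyl proton kinetically (the ester α-protons are less acidic), Claisen-type trifluoroacetylation activates that carbon, and mesyl azide then transfers N2 with loss of the trifluoroacetyl group, a sequence suited to base-sensitive α,β-unsaturated methyl ketones.

Step 3
Reactants: 5 (R)-2-hydroxy-3-methylbutanoic acid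
Product: 6 methyl (R)-2-hydroxy-3-methylbutanoate
Conditions: MeOH, H2SO4 (cat.), 65 °C
Reagents that add atoms: methanol, CO
Why: Fischer esterification under acid catalysis, in which no bond to the stereocentre is made or broken, so the R configuration should be carried over unchanged.

Step 4
Reactants: 6 methyl (R)-2-hydroxy-3-methylbutanoate
Product: 7 methyl (R)-2-(tert-butyldimethylsilyloxy)-3-methylbutanoate
Conditions: TBSCl, imidazole, DMF, 20 °C
Reagents that add atoms: tert-butyldimethylsilyl chloride, CC(C)(C)[Si](C)(C)Cl
Why: Imidazole-promoted O-silylation of a secondary alcohol; the tert-butyldimethylsilyl ether is chosen because it is non-chelating in step 6 and outlasts the triethylsilyl ether in step 12.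

Step 5
Reactants: 7 methyl (R)-2-(tert-butyldimethylsilyloxy)-3-methylbutanoate
Product: 8 (R)-2-(tert-butyldimethylsilyloxy)-3-methylbutanal
Conditions: i-Bu2AlH (1.1 equiv), CH2Cl2, −78 °C; MeOH, then aq. KNaC4H4O6
Reagents that add atoms: none
Why: Partial reduction of an ester with i-Bu2AlH at −78 °C, where the tetrahedral aluminium hemiacetal persists until work-up, should stop at the aldehyde, which is used at once so that the α-stereocentre has no chance to epimerise.

Step 6
Reactants: 8 (R)-2-(tert-butyldimethylsilyloxy)-3-methylbutanal; 9 chloroacetaldehyde dimethyl acetal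
Product: 11 (3S,4R)-4-(tert-butyldimethylsilyloxy)-1-methoxy-5-methylhex-1-yn-3-ol, via lithium methoxyacetylide 10 (not isolated)
Conditions: Et2NH, n-BuLi (3 equiv each), THF, 0 °C; 9, 0 °C; then 8, −78 °C; aq. NaHCO3
Reagents that add atoms: none
Why: Lithium diethylamide strips MeOH and HCl from the chloroacetal and metalates the methoxyacetylene formed, and the alkynyllithium adds to the aldehyde (1,2-carbonyl addition) under Felkin–Anh control by the non-chelating α-silyloxy group, which should favour the 3,4-anti carbinol at a centre that step 13 removes anyway.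

Step 7
Reactants: 11 (3S,4R)-4-(tert-butyldimethylsilyloxy)-1-methoxy-5-methylhex-1-yn-3-ol
Product: 12 (3S,4R)-4-(tert-butyldimethylsilyloxy)-1-methoxy-5-methyl-3-(triethylsilyloxy)hex-1-yne
Conditions: TESCl, imidazole, DMAP (cat.), DMF, 0 → 20 °C
Reagents that add atoms: chlorotriethylsilane, CC[Si](CC)(CC)Cl
Why: Imidazole-buffered O-silylation, a base-only medium that the acid-labile ynol ether tolerates, caps the propargylic alcohol as a triethylsilyl ether so that it cannot add to the ketene in step 8.

Step 8
Reactants: 4 methyl (E)-7-diazo-6-oxohept-4-enoate; 12 (3S,4R)-4-(tert-butyldimethylsilyloxy)-1-methoxy-5-methyl-3-(triethylsilyloxy)hex-1-yne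
Product: 17 methyl 3-{3-[(1S,2R)-2-(tert-butyldimethylsilyloxy)-3-methyl-1-(triethylsilyloxy)butyl]-2-hydroxy-4-methoxyphenyl}propanoate, via vinylketene 13 (not isolated), via vinylcyclobutenone 14 (not isolated), via dienylketene 15 (not isolated), via cyclohexadienone 16 (not isolated)
Conditions: hν (medium-pressure Hg lamp, Vycor filter), ClCH2CH2Cl, 20 °C; then 80 °C in the dark
Reagents that add atoms: none
Why: Light expels N2 from 4 and the Wolff shift of the alkenyl group (which creates C5–C6) gives vinylketene 13; its electrophilic carbonyl carbon (future C8a) is attacked by the nucleophilic, side-chain-bearing alkyne carbon of 12 while the ketene α-carbon bonds to the methoxy-bearing carbon, a (2+2) cycloaddition that forms C8a–C8 and C7–C6 in cyclobutenone 14. On warming, conrotatory four-electron ring opening gives dienylketene 15, and the benzene ring closes by thermal disrotatory six-electron electrocyclisation (C8a–C4a) to dienone 16, which tautomerises to phenol 17. This is the Danheiser benzannulation in its photochemical diazoketone variant, for which alkoxy- and siloxyalkynes are the usual ketenophiles and resorcinol monoethers the usual products. No lasting stereocentre is created (the sp3 ring carbons of 14 and 16 are transient), and C1' and C2' are untouched because the medium is neutral and C2' is not yet next to a carbonyl group. The step needs regiocontrol in the cycloaddition, which the oxygen-polarised triple bond of 12 secures, and a heat-stable alkyne, which the methyl ynol ether provides because it has no β-hydrogen for retro-ene loss of an alkene; the E geometry of 13 also keeps the chain CH2 away from the ketene and so excludes a 1,5-hydrogen shift.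

Step 9
Reactants: 17 methyl 3-{3-[(1S,2R)-2-(tert-butyldimethylsilyloxy)-3-methyl-1-(triethylsilyloxy)butyl]-2-hydroxy-4-methoxyphenyl}propanoate
Product: 18 3-{3-[(1S,2R)-2-(tert-butyldimethylsilyloxy)-3-methyl-1-(triethylsilyloxy)butyl]-2-hydroxy-4-methoxyphenyl}propanoic acid
Conditions: LiOH·H2O, THF/MeOH/H2O, 20 °C; then aq. HCl to pH 4, 0 °C
Reagents that add atoms: lithium hydroxide monohydrate, [Li+].[OH-].O
Why: Saponification of the methyl ester by hydroxide; the two hindered secondary silyl ethers are stable to LiOH at 20 °C, and migration of a silyl group onto the phenoxide is thermodynamically disfavoured.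

Step 10
Reactants: 18 3-{3-[(1S,2R)-2-(tert-butyldimethylsilyloxy)-3-methyl-1-(triethylsilyloxy)butyl]-2-hydroxy-4-methoxyphenyl}propanoic acid
Product: 19 8-[(1S,2R)-2-(tert-butyldimethylsilyloxy)-3-methyl-1-(triethylsilyloxy)butyl]-7-methoxy-3,4-dihydro-2H-chromen-2-one
Conditions: EDC·HCl, DMAP (cat.), CH2Cl2 (dilute), 0 → 20 °C
Reagents that add atoms: none
Why: Carbodiimide-mediated (Steglich-type) lactonisation, in which the activated acid is captured by the ortho phenol through a six-membered transition state, closes the pyranone ring under neutral conditions that spare the benzylic triethylsilyl ether, which a hot sulfonic-acid transesterification of 17 would endanger.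

Step 11
Reactants: 19 8-[(1S,2R)-2-(tert-butyldimethylsilyloxy)-3-methyl-1-(triethylsilyloxy)butyl]-7-methoxy-3,4-dihydro-2H-chromen-2-one
Product: 21 8-[(1S,2R)-2-(tert-butyldimethylsilyloxy)-3-methyl-1-(triethylsilyloxy)butyl]-7-methoxy-2H-chromen-2-one, via phenylselanyl lactone 20 (not isolated)
Conditions: LiN(SiMe3)2, THF, −78 °C; PhSeCl, −78 °C; then H2O2 (30% aq.), pyridine, CH2Cl2, 0 → 20 °C
Reagents that add atoms: none
Why: α-Selenenylation of the lactone lithium enolate followed by oxidation and selenoxide syn-elimination, which can only take a hydrogen from C4, should introduce the C3=C4 bond, the enolate being kept at −78 °C so that it does not expel the phenoxide.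

Step 12
Reactants: 21 8-[(1S,2R)-2-(tert-butyldimethylsilyloxy)-3-methyl-1-(triethylsilyloxy)butyl]-7-methoxy-2H-chromen-2-one
Product: 22 8-[(1S,2R)-2-(tert-butyldimethylsilyloxy)-1-hydroxy-3-methylbutyl]-7-methoxy-2H-chromen-2-one
Conditions: HF·pyridine, pyridine, THF, 0 °C
Reagents that add atoms: none
Why: Selective acidic desilylation: buffered HF·pyridine cleaves a triethylsilyl ether much faster than a secondary tert-butyldimethylsilyl ether, and the acidic medium gives no alkoxide that could move the remaining silyl group from the C2' to the C1' oxygen.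

Step 13
Reactants: 22 8-[(1S,2R)-2-(tert-butyldimethylsilyloxy)-1-hydroxy-3-methylbutyl]-7-methoxy-2H-chromen-2-one
Product: 23 8-[(2R)-2-(tert-butyldimethylsilyloxy)-3-methylbutanoyl]-7-methoxy-2H-chromen-2-one
Conditions: Dess–Martin periodinane, NaHCO3, CH2Cl2, 0 → 20 °C
Reagents that add atoms: none
Why: Dess–Martin oxidation of the hindered benzylic alcohol under bicarbonate buffer should give the aryl ketone without exposing the now enolisable C2' centre to base.

Step 14
Reactants: 23 8-[(2R)-2-(tert-butyldimethylsilyloxy)-3-methylbutanoyl]-7-methoxy-2H-chromen-2-one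
Product: 24 8-[(2R)-2-hydroxy-3-methylbutanoyl]-7-methoxy-2H-chromen-2-one
Conditions: HF (48% aq.), MeCN, 0 → 20 °C
Reagents that add atoms: none
Why: Desilylation with aqueous HF in acetonitrile, an acidic and non-basic fluoride source, should free the C2' hydroxyl without epimerisation or α-ketol isomerisation and without opening the coumarin lactone.

Step 15
Reactants: 24 8-[(2R)-2-hydroxy-3-methylbutanoyl]-7-methoxy-2H-chromen-2-one; 25 3-methylbut-2-enoic acid
Product: 26 (2R)-1-(7-methoxy-2-oxo-2H-chromen-8-yl)-3-methyl-1-oxobutan-2-yl 3-methylbut-2-enoate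
Conditions: EDC·HCl, DMAP (0.2 equiv), CH2Cl2, 0 °C
Reagents that add atoms: none
Why: Steglich esterification of the C2' hydroxyl with the free acid; the bond is formed at oxygen, so the R configuration is retained, and avoiding the acid chloride/tertiary amine pair avoids the vinylketene pathway that moves the senecioyl double bond out of conjugation.

Compound list
1 | methyl 4-oxobutanoate | COC(=O)CCC=O | starting material
2 | methyl (E)-6-oxohept-4-enoate | COC(=O)CC/C=C/C(C)=O | intermediate
3 | methyl (E)-9,9,9-trifluoro-6,8-dioxonon-4-enoate (trifluoroacetyl diketone) | COC(=O)CC/C=C/C(=O)CC(=O)C(F)(F)F | intermediate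
4 | methyl (E)-7-diazo-6-oxohept-4-enoate | COC(=O)CC/C=C/C(=O)C=[N+]=[N-] | intermediate
5 | (R)-2-hydroxy-3-methylbutanoic acid | CC(C)[C@@H](O)C(=O)O | starting material
6 | methyl (R)-2-hydroxy-3-methylbutanoate | CC(C)[C@@H](O)C(=O)OC | intermediate
7 | methyl (R)-2-(tert-butyldimethylsilyloxy)-3-methylbutanoate | CC(C)[C@@H](O[Si](C)(C)C(C)(C)C)C(=O)OC | intermediate
8 | (R)-2-(tert-butyldimethylsilyloxy)-3-methylbutanal | CC(C)[C@@H](O[Si](C)(C)C(C)(C)C)C=O | intermediate
9 | chloroacetaldehyde dimethyl acetal (2-chloro-1,1-dimethoxyethane) | COC(CCl)OC | starting material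
10 | lithium methoxyacetylide | [Li]C#COC | intermediate
11 | (3S,4R)-4-(tert-butyldimethylsilyloxy)-1-methoxy-5-methylhex-1-yn-3-ol | COC#C[C@H](O)[C@H](O[Si](C)(C)C(C)(C)C)C(C)C | intermediate
12 | (3S,4R)-4-(tert-butyldimethylsilyloxy)-1-methoxy-5-methyl-3-(triethylsilyloxy)hex-1-yne | COC#C[C@H](O[Si](CC)(CC)CC)[C@H](O[Si](C)(C)C(C)(C)C)C(C)C | intermediate
13 | methyl (4E)-7-oxohepta-4,6-dienoate (vinylketene) | COC(=O)CC/C=C/C=C=O | intermediate
14 | methyl (4E)-5-{2-methoxy-3-[(1S,2R)-2-(tert-butyldimethylsilyloxy)-3-methyl-1-(triethylsilyloxy)butyl]-4-oxocyclobut-2-en-1-yl}pent-4-enoate (vinylcyclobutenone, ring carbon 1 as a mixture of epimers) | COC(=O)CC/C=C/C1C(=O)C(=C1OC)[C@H](O[Si](CC)(CC)CC)[C@H](O[Si](C)(C)C(C)(C)C)C(C)C | intermediate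
15 | methyl (4E,6E)-8-[(1S,2R)-2-(tert-butyldimethylsilyloxy)-3-methyl-1-(triethylsilyloxy)butyl]-7-methoxy-9-oxonona-4,6,8-trienoate (dienylketene) | COC(=O)CC/C=C/C=C(OC)\C(=C=O)[C@H](O[Si](CC)(CC)CC)[C@H](O[Si](C)(C)C(C)(C)C)C(C)C | intermediate
16 | methyl 3-{5-[(1S,2R)-2-(tert-butyldimethylsilyloxy)-3-methyl-1-(triethylsilyloxy)butyl]-4-methoxy-6-oxocyclohexa-2,4-dien-1-yl}propanoate (cyclohexadienone, ring carbon 1 as a mixture of epimers) | COC(=O)CCC1C=CC(OC)=C([C@H](O[Si](CC)(CC)CC)[C@H](O[Si](C)(C)C(C)(C)C)C(C)C)C1=O | intermediate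
17 | methyl 3-{3-[(1S,2R)-2-(tert-butyldimethylsilyloxy)-3-methyl-1-(triethylsilyloxy)butyl]-2-hydroxy-4-methoxyphenyl}propanoate | COC(=O)CCc1ccc(OC)c([C@H](O[Si](CC)(CC)CC)[C@H](O[Si](C)(C)C(C)(C)C)C(C)C)c1O | intermediate
18 | 3-{3-[(1S,2R)-2-(tert-butyldimethylsilyloxy)-3-methyl-1-(triethylsilyloxy)butyl]-2-hydroxy-4-methoxyphenyl}propanoic acid | OC(=O)CCc1ccc(OC)c([C@H](O[Si](CC)(CC)CC)[C@H](O[Si](C)(C)C(C)(C)C)C(C)C)c1O | intermediate
19 | 8-[(1S,2R)-2-(tert-butyldimethylsilyloxy)-3-methyl-1-(triethylsilyloxy)butyl]-7-methoxy-3,4-dihydro-2H-chromen-2-one | COc1ccc2CCC(=O)Oc2c1[C@H](O[Si](CC)(CC)CC)[C@H](O[Si](C)(C)C(C)(C)C)C(C)C | intermediate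
20 | 8-[(1S,2R)-2-(tert-butyldimethylsilyloxy)-3-methyl-1-(triethylsilyloxy)butyl]-7-methoxy-3-(phenylselanyl)-3,4-dihydro-2H-chromen-2-one (C3 as a mixture of epimers) | COc1ccc2CC([Se]c3ccccc3)C(=O)Oc2c1[C@H](O[Si](CC)(CC)CC)[C@H](O[Si](C)(C)C(C)(C)C)C(C)C | intermediate
21 | 8-[(1S,2R)-2-(tert-butyldimethylsilyloxy)-3-methyl-1-(triethylsilyloxy)butyl]-7-methoxy-2H-chromen-2-one | COc1ccc2ccc(=O)oc2c1[C@H](O[Si](CC)(CC)CC)[C@H](O[Si](C)(C)C(C)(C)C)C(C)C | intermediate
22 | 8-[(1S,2R)-2-(tert-butyldimethylsilyloxy)-1-hydroxy-3-methylbutyl]-7-methoxy-2H-chromen-2-one | COc1ccc2ccc(=O)oc2c1[C@H](O)[C@H](O[Si](C)(C)C(C)(C)C)C(C)C | intermediate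
23 | 8-[(2R)-2-(tert-butyldimethylsilyloxy)-3-methylbutanoyl]-7-methoxy-2H-chromen-2-one | COc1ccc2ccc(=O)oc2c1C(=O)[C@H](O[Si](C)(C)C(C)(C)C)C(C)C | intermediate
24 | 8-[(2R)-2-hydroxy-3-methylbutanoyl]-7-methoxy-2H-chromen-2-one | COc1ccc2ccc(=O)oc2c1C(=O)[C@H](O)C(C)C | intermediate
25 | 3-methylbut-2-enoic acid | CC(C)=CC(=O)O | starting material
26 | (2R)-1-(7-methoxy-2-oxo-2H-chromen-8-yl)-3-methyl-1-oxobutan-2-yl 3-methylbut-2-enoate | COc1ccc2ccc(=O)oc2c1C(=O)[C@H](OC(=O)C=C(C)C)C(C)C | target

Total step count: 15 (steps 1–2 for the diazo enone, steps 3–7 for the alkyne, step 8 for the union, steps 9–15 after it).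
Longest linear sequence: 13 steps (5 → 26, steps 3–15).

Steps most likely to fail

Step 8. The photogenerated vinylketene may be captured too slowly by the crowded, branched alkyne carbon. It would then be lost to dimerisation, to O-acylation of phenol already formed, or to photoisomerisation of the enone followed by a 1,5-hydrogen shift. The fallback sets out from 4 and 12 and returns at 17; it makes the same ketene thermally, slowly and in the dark. Diazoketone 4 undergoes a Wolff rearrangement catalysed by AgO2CPh and Et3N in aqueous THF, and water traps the ketene as (3E)-7-methoxy-7-oxohept-3-enoic acid F1. Oxalyl chloride with catalytic DMF converts this into methyl (4E)-7-chloro-7-oxohept-4-enoate F2. Slow addition of F2 to a solution of 12 and Et3N in toluene at 20 °C releases vinylketene 13 by dehydrochlorination at a low stationary concentration, the way ketenes from acid chlorides are combined with alkoxyalkynes to give 3-alkoxycyclobutenones. After the ammonium salt is filtered off, heating to 80 °C should take 14 through 15 and 16 to 17.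

Step 11. The aryl-ester enolate may fragment by expelling the phenoxide (ketene formation), or selenenylation may occur twice. The fallback sets out from 19, returns at 21 and makes no new compound (F0). It dehydrogenates without any enolate: DDQ in 1,4-dioxane at 100 °C abstracts hydride from C4, which is benzylic and para to the C7 methoxy group, and the cation loses the C3 proton to give the coumarin.

Step 15. Acylation at the hindered C2' hydroxyl may be slow, leaving time for rearrangement of the O-acylisourea, for base-induced migration of the senecioyl double bond out of conjugation, or for epimerisation at C2' by DMAP. The fallback sets out from 24 and 25 and returns at 26; it removes the amine base altogether. Acid 25 is dehydrated with DCC (0.5 equiv, CH2Cl2) to 3-methylbut-2-enoic anhydride F3, and 24 is acylated with F3 under Lewis acid catalysis by Sc(OSO2CF3)3 in MeCN at −20 °C.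

Further compounds
F1 | step 8 | (3E)-7-methoxy-7-oxohept-3-enoic acid | OC(=O)C/C=C/CCC(=O)OC
F2 | step 8 | methyl (4E)-7-chloro-7-oxohept-4-enoate | COC(=O)CC/C=C/CC(=O)Cl
F0 | step 11 | none | none
F3 | step 15 | 3-methylbut-2-enoic anhydride | CC(C)=CC(=O)OC(=O)C=C(C)C
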